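The data stem from a simulated flask with constants of no real substance; the scatter is artificial.

Slowness is what we can work with. In the epsilon run, other capture product stood at 14 % after 5.00 h and 21 % after 30.0 h, so a first-order rise gives a reading of about 4.55 h for the time constant with which molecules reach the fork between target and other capture product.

| setting | epsilon | beta | zeta | gamma | east | south-east | south-west |
|---|---|---|---|---|---|---|---|
| starting material | 0.30 M | 0.42 M | 0.66 M | 0.30 M | 0.30 M (fed, over 20 h) | 0.30 M | 0.30 M |
| first nucleophile | 0.21 M | 0.21 M | 0.21 M | 0.21 M | 0.210 M | 0.210 M | 0.210 M |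
| second nucleophile | 0.33 M | 0.33 M | 0.33 M | 0.17 M | 0.330 M | 0.330 M | 0.330 M (fed, over 20 h) |
| capture agent | 0.030 M | 0.030 M | 0.030 M | 0.030 M | 0.0300 M | 0.0300 M | 0.0300 M |
| remark | run made earlier | run made earlier | run made earlier | run made earlier | all else is in the flask from the start; the feed brings no volume worth counting | everything together at the start | all else is in the flask from the start; the feed brings no volume worth counting |
| time |  |  |  |  | 30 h | 30 h | 30 h |

| run | time / h | target / % | other capture product / % |
|---|---|---|---|
| epsilon | 2.50 | 6 | 9 |
| epsilon | 5.00 | 8 | 14 |
| epsilon | 8.00 | 6 | 14 |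
| epsilon | 15.0 | 9 | 19 |
| epsilon | 30.0 | 8 | 21 |
| beta | 2.50 | 2 | 6 |
| beta | 5.00 | 4 | 12 |
| beta | 8.00 | 5 | 14 |
| beta | 15.0 | 4 | 20 |
| beta | 30.0 | 5 | 16 |
| zeta | 6.00 | 6 | 10 |
| zeta | 12.0 | 4 | 22 |
| zeta | 20.0 | 5 | 14 |
| zeta | 25.0 | 6 | 15 |
| zeta | 30.0 | 4 | 18 |
| gamma | 2.50 | 5 | 6 |
| gamma | 5.00 | 6 | 3 |
| gamma | 8.00 | 7 | 9 |
| gamma | 15.0 | 7 | 9 |
| gamma | 30.0 | 11 | 13 |

(readings scatter by 1.5 percentage points)

- the numbers in the tables scatter by 1.5 percentage points (one standard deviation)

1. which flask leads in share of target in target plus other capture product ("all alike" within 1.5 percentage points) (east / south-east / south-west / all alike)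
2. share of target in target plus other capture product at the end, east
3. share of target in target plus other capture product at the end, south-east
4. share of target in target plus other capture product at the end, south-west

For whoever takes over the bench: follow one molecule to that fork. We reckon its chances with the fork constant, our selectivity factor: the ratio of target to other capture product, multiplied by the second nucleophile met at the fork, taken at 0.21 M of first nucleophile. Pooled readings with charged amounts give 0.159 M for epsilon and 0.153 M for gamma, so we carry their mean, 0.156 M.

East and south-east both have the full 0.330 M in the flask from the start, which gives us a share of 32.1 % in each. In south-west, second nucleophile builds up over 20 h, so a molecule arriving after one time constant meets about 0.0751 M, less than the full charge, and our share is 67.5 %. Leave that feed at its set rate: in our reckoning the level met is the charge times the ratio of time constant to feed time, 0.228.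

The forecast gives south-west the lead, with east 36 %, south-east 31 % and south-west 62 %, holding that “South-west keeps the second nucleophile low during the main product-forming period”; our south-west stands higher and our east lower.

South-west leads with 57.2 %, against 28.2 % for east and 27.6 % for south-east. South-west ended with 5.73 % of other capture product, where south-east ended with 18.0 %. Read through the fork constant, south-west's final ratio of 1.34 corresponds to a level of 0.116 M, more than our 0.0751 M and less than the mean of 0.156 M in south-west over the first 20 h.

    target ⇌ isomer of the product (K = 2.90, k = 0.0300 min⁻¹)
    open intermediate + capture agent → trapped intermediate (k = 0.00930 L mol⁻¹ min⁻¹)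
    starting material → open intermediate (k = 0.00310 min⁻¹)
    starting material + target → side product (k = 0.0130 L mol⁻¹ min⁻¹)
    first nucleophile + open intermediate → target (k = 0.130 L mol⁻¹ min⁻¹)
    open intermediate → solvolysis product (k = 0.0280 min⁻¹)
    second nucleophile + open intermediate → other capture product (k = 0.0380 L mol⁻¹ min⁻¹)

A neighbour of south-west is charged with 0.83 M of second nucleophile. Scaling that level with the charge gives 0.293 M and a share of 34.7 %; the computed flask gives 36.6 %.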